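If you want to know where the catalyst of this flask stands at 20% conversion, count what one passage through catalyst intermediate B costs before you count anything else.

substrate 1.0 M; reagent 1.50 M; capture agent 0.100 M; free catalyst 50 mM; added ligand 46 mM

    reagent + free catalyst → catalyst intermediate A (k1 = 0.0056 M⁻¹ s⁻¹)
    substrate + catalyst intermediate A → catalyst intermediate B (k2 = 0.19 M⁻¹ s⁻¹)
    catalyst intermediate B → free catalyst + target (k3 = 0.0011 s⁻¹)
    free catalyst + added ligand ⇌ idle complex (K4 = 540 M⁻¹, k4 = 0.0016 M⁻¹ s⁻¹)
    catalyst intermediate B + capture agent → trapped intermediate (k5 = 0.0016 M⁻¹ s⁻¹)

- the form that holds most of the catalyst when 20% of the substrate are converted (catalyst intermediate B / idle complex / free catalyst / catalyst intermediate A / trapped intermediate)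
- its share of the catalyst then

In this flask, catalyst intermediate B has two exits: it releases target by step 3, or it meets capture agent by step 5. I take the ratio of those two rates, with capture agent at its charge, and call it the turns per capture, 6.88. With capture agent held at its charge, that many target leave for each catalyst lost.

One small correction follows. Inside the working round, with reagent at its charge, free catalyst stands to B as release stands to loading, 0.131, so I put B at 88.4% of the catalyst still in the round. I set aside catalyst intermediate A and the idle complex: with substrate at its charge, step 2 empties A at 680 h⁻¹, faster than B releases, and at the start free catalyst meets reagent at 110 times its forward rate of meeting added ligand.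

Now count in fractions of the catalyst charge. The substrate converted is 4.00 catalyst charges, and it sits in target, trapped intermediate and B:

converted = turns per capture × trapped share + trapped share + share in B

share in B = 88.4% × (what is not trapped)

trapped share = 44.6%, share in B = 49.0%

Set beside this flask its neighbour, with the same charges and step 5 struck out. There the trapped share is nil, and by the same reckoning I put B at 88.4%; target leaves from B, so the neighbour's rate at this conversion comes out at 1.80 times this flask's.

So for this flask I commit to catalyst intermediate B, the resting state of the round, at 49.0%, ahead of the trapped intermediate outside the round.

The forecast names catalyst intermediate B at 49%, and says that “capture has slowly drained roughly 40% of the catalyst”, where I reckoned 44.6%.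

The flask gives catalyst intermediate B at 48.2% after 1.24 h, with the trapped intermediate at 40.5%, behind by 7.6 percentage points.

The capture step is what separates this flask from its neighbour: with it struck out, the rate at this conversion is 1.73 times the actual one, where the turns per capture gave 1.80. Read from this flask's shares, target per trapped catalyst comes to 7.68 against the 6.88 reckoned, and by then the trapped intermediate has used 20.3% of the capture agent charged.

The constants used here were chosen freely; the result is computed.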